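**Retrosynthetic overview**

1. Numbering: upper guaianolide unit C1–C15, lower 1,10-seco-eudesmanolide unit primed. The strategy rests on C7 and C8 of the seven-membered ring B, adjacent stereocentres that carry C11 and the lactone oxygen trans to each other. They are made by adding a C11–C13 alkenyl cuprate to a C7=C8–C9(=O) enone and oxygenating the C8 enolate; the C9 ketone is then removed and the α-methylene lactone closed last with MnO2.
2. The ring B enone comes from ring-closing metathesis (C7=C8) of a C5 allyl arm with a C9 vinyl carbinol arm, then oxidation; the allyl group comes from Stille coupling of a C5 enol triflate.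
3. The norbornene core (C1, C2, C3, C4=C5, C13', C11') with spiro centre C11' comes from a Diels–Alder reaction of a 2-silyloxy-5-acetoxycyclopentadiene (Piancatelli cyclopentenone, C10 from an Evans aldol) with α-methylene lactone 31.
4. Lactone 31 comes from (S)-carvone: directed epoxidation and selenoxide transposition set C10'–OH, alkoxymercuration sets C8'–O, and a Shapiro/boronate 1,2-migration with (R)-boronic ester 23 sets C4' and the C5'=C6' alkene.
5. Ring order: lower cyclohexene (carvone) → lower lactone ring (as tetrahydrofuran, step 8) → cyclopentenone (step 20) → norbornene rings (step 25) → ring B (step 29) → upper lactone (step 38).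

Key step: step 32

Remark: C9 is carried as an epimer mixture in 40–47 and 56–57 (left unmarked in the SMILES) because it ends as a carbonyl and then a methylene; in 52 and 53 the tertiary hydroxyl is drawn as OH although it will be present as its lithium alkoxide.

**Part A – dienophile 31 from (S)-carvone**

Step 1
Reactants: 1 (S)-(+)-carvone
Product: 2 (5S)-5-(3-chloroprop-1-en-2-yl)-2-methylcyclohex-2-en-1-one
Conditions: Ca(OCl)2, CO2 (dry ice), CH2Cl2/H2O, 0 °C
Reagents that add atoms: calcium hypochlorite, [Ca+2].[O-]Cl.[O-]Cl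
Why: Ene-type allylic chlorination by HOCl should occur only at the electron-rich isopropenyl group, the enone alkene being deactivated, and leaves C7' untouched.

Step 2
Reactants: 2 (5S)-5-(3-chloroprop-1-en-2-yl)-2-methylcyclohex-2-en-1-one
Product: 4 (5S)-5-(3-hydroxyprop-1-en-2-yl)-2-methylcyclohex-2-en-1-one, via allylic acetate 3 (not isolated)
Conditions: KOAc, n-Bu4NI (cat.), DMF, 60 °C; then K2CO3, MeOH, 23 °C
Reagents that add atoms: potassium acetate, CC(=O)[O-].[K+]
Why: SN2 displacement of the primary allylic chloride by acetate followed by transesterification should give the allylic alcohol.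

Step 3
Reactants: 4 (5S)-5-(3-hydroxyprop-1-en-2-yl)-2-methylcyclohex-2-en-1-one
Product: 5 (5S)-5-[3-(tert-butyldimethylsilyloxy)prop-1-en-2-yl]-2-methylcyclohex-2-en-1-one
Conditions: TBSCl, imidazole, DMF, 23 °C
Reagents that add atoms: tert-butyldimethylsilyl chloride, CC(C)(C)[Si](C)(C)Cl
Why: Silylation of the primary alcohol masks the second allylic alcohol so that it cannot direct the later epoxidation.

Step 4
Reactants: 5 (5S)-5-[3-(tert-butyldimethylsilyloxy)prop-1-en-2-yl]-2-methylcyclohex-2-en-1-one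
Product: 6 (1S,5S)-5-[3-(tert-butyldimethylsilyloxy)prop-1-en-2-yl]-2-methylcyclohex-2-en-1-ol
Conditions: NaBH4, CeCl3·7H2O, MeOH, –78 → 0 °C
Reagents that add atoms: none
Why: Luche 1,2-reduction of the carvone enone should give the cis allylic alcohol (hydroxyl cis to the C7' side chain), the known preference of this ring system.

Step 5
Reactants: 6 (1S,5S)-5-[3-(tert-butyldimethylsilyloxy)prop-1-en-2-yl]-2-methylcyclohex-2-en-1-ol
Product: 7 all-cis epoxy alcohol (C9'–C10' epoxide, C5' hydroxyl and C7' side chain on one face)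
Conditions: VO(acac)2 (cat.), t-BuOOH, CH2Cl2, 0 → 23 °C
Reagents that add atoms: tert-butyl hydroperoxide, CC(C)(C)OO
Why: Hydroxyl-directed epoxidation delivers oxygen syn to the allylic alcohol, which places the C10' oxygen on the face of the side chain, and leaves the remote 1,1-disubstituted alkene alone.

Step 6
Reactants: 7 all-cis epoxy alcohol
Product: 10 5-[3-(tert-butyldimethylsilyloxy)prop-1-en-2-yl]-2-methylcyclohex-3-ene-1,2-diol (both hydroxyls cis to the side chain), via hydroxy selenide 8 (not isolated), via selenoxide 9 (not isolated)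
Conditions: PhSeSePh, NaBH4, EtOH, 0 → 78 °C; then 30% H2O2, pyridine, THF, 0 → 23 °C
Reagents that add atoms: none
Why: Selenolate opens the epoxide at the less substituted C9' with inversion, and selenoxide syn-elimination can only use C8'–H because C10' has no hydrogen, so the tertiary allylic alcohol forms with the C10' configuration of the epoxide retained.

Step 7
Reactants: 10 silyl ether diol
Product: 11 5-(3-hydroxyprop-1-en-2-yl)-2-methylcyclohex-3-ene-1,2-diol (same configuration)
Conditions: TBAF, THF, 0 → 23 °C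
Reagents that add atoms: none
Why: Fluoride cleaves the only silyl ether and frees the primary hydroxyl needed as the internal nucleophile.

Step 8
Reactants: 11 triol
Product: 13 cis-fused 6-methyl-3-methylideneoctahydro-1-benzofuran-5,6-diol (ring oxygen and both hydroxyls on one face), via organomercurial 12 (not isolated)
Conditions: Hg(OCOCF3)2, THF, 0 °C; then NaBH4, 3 M NaOH, 0 °C
Reagents that add atoms: none
Why: In this intramolecular alkoxymercuration–demercuration the primary hydroxyl attacks C8' of the mercurinium ion in a 5-exo mode from the face of its tether, which sets the C8' oxygen cis to C7' (the future cis lactone fusion), and NaBH4 replaces mercury at C9' by hydrogen.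

Step 9
Reactants: 13 cyclic ether diol
Product: 14 6-hydroxy-6-methyl-3-methylidenehexahydro-1-benzofuran-5(4H)-one
Conditions: Dess–Martin periodinane, NaHCO3, CH2Cl2, 23 °C
Reagents that add atoms: none
Why: Only the secondary C5' alcohol can be oxidised; the tertiary C10' alcohol and the ether are inert.

Step 10
Reactants: 14 hydroxy ketone
Product: 15 tert-butyldimethylsilyl ether of 14
Conditions: TBSOTf, 2,6-lutidine, CH2Cl2, 0 → 23 °C
Reagents that add atoms: tert-butyldimethylsilyl triflate, CC(C)(C)[Si](C)(C)OS(=O)(=O)C(F)(F)F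
Why: Silyl triflate with a hindered pyridine base silylates the tertiary alcohol, which would otherwise quench organolithiums and undergo oxidative transposition later.

Step 11
Reactants: 15 silyloxy ketone
Product: 16 2,4,6-triisopropylbenzenesulfonylhydrazone of 15
Conditions: 2,4,6-(i-Pr)3C6H2SO2NHNH2, HCl (cat.), MeCN, 23 °C
Reagents that add atoms: 2,4,6-triisopropylbenzenesulfonyl hydrazide, CC(C)c1cc(C(C)C)c(S(=O)(=O)NN)c(C(C)C)c1
Why: Acid-catalysed condensation gives the hydrazone with the sulfonamide nitrogen turned away from quaternary C10', ready for Shapiro deprotonation at C6'.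

Step 12
Reactants: 17 allyloxy(tert-butyl)dimethylsilane; 18 pinacolborane
Product: 19 tert-butyldimethyl[3-(4,4,5,5-tetramethyl-1,3,2-dioxaborolan-2-yl)propoxy]silane
Conditions: [Ir(cod)Cl]2 (cat.), Ph2PCH2PPh2, CH2Cl2, 23 °C
Reagents that add atoms: none
Why: Iridium-catalysed hydroboration of a terminal alkene with pinacolborane is anti-Markovnikov and gives the primary boronic ester.

Step 13
Reactants: 20 ethyl 2,4,6-triisopropylbenzoate; 19 primary boronic ester
Product: 23 (R)-tert-butyldimethyl{[4-(4,4,5,5-tetramethyl-1,3,2-dioxaborolan-2-yl)pentyl]oxy}silane, via lithiated benzoate 21 (not isolated), via boronate complex 22 (not isolated)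
Conditions: s-BuLi, (–)-sparteine, Et2O, –78 °C; then 19, –78 °C; then MgBr2·OEt2, 35 °C
Reagents that add atoms: none
Why: Lithiation–borylation: sparteine-controlled removal of the pro-S proton, borylation with retention and 1,2-metallate rearrangement with inversion (benzoate leaves) should give the (R)-secondary boronic ester, which fixes C4'.

Step 14
Reactants: 16 hydrazone; 23 (R)-boronic ester
Product: 28 6-(tert-butyldimethylsilyloxy)-6-methyl-3-methylidene-5-[(2R)-5-(tert-butyldimethylsilyloxy)pentan-2-yl]-2,3,3a,6,7,7a-hexahydro-1-benzofuran, via alkenyllithium 24 (not isolated), via alkenyl boronate complex 25 (not isolated), via selanyl boronic ester 26 (not isolated), via selenoxide 27 (not isolated)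
Conditions: n-BuLi (2.1 equiv), THF, –78 → 0 °C; then 23, –78 °C; then PhSeCl, –78 → 0 °C; then m-CPBA, –45 → 23 °C
Reagents that add atoms: none
Why: Shapiro reaction gives the C5' alkenyllithium (only C6' has α-hydrogens); its boronate complex undergoes selenium-induced 1,2-migration of the secondary alkyl group with retention at C4' (Zweifel-type olefination), and the selenoxide–boron syn-elimination fits the cis boron/selenium arrangement that the ring enforces, placing the alkene at C5'=C6'.

Step 15
Reactants: 28 cyclic allylic ether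
Product: 29 bis-silylated α-methylene lactone (2-oxo derivative of 28)
Conditions: CrO3·2C5H5N, CH2Cl2, 23 °C
Reagents that add atoms: chromium trioxide, O=[Cr](=O)=O
Why: Allylic ether oxidation should take place at C12', the only methylene that is both allylic and α to the ether oxygen, converting the 3-methylidenetetrahydrofuran into the α-methylene-γ-butyrolactone; the tertiary allylic oxygen is protected against oxidative transposition.

Step 16
Reactants: 29 bis-silylated lactone
Product: 30 dihydroxy lactone (C10'–OH and C1'–OH free)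
Conditions: HF·pyridine, pyridine, THF, 0 → 23 °C
Reagents that add atoms: none
Why: Buffered HF removes both silyl ethers without base that could add to the α-methylene lactone.

Step 17
Reactants: 30 dihydroxy lactone
Product: 31 (4R)-4-[(3aS,6R,7aS)-6-hydroxy-6-methyl-3-methylidene-2-oxo-2,3,3a,6,7,7a-hexahydro-1-benzofuran-5-yl]pentyl acetate
Conditions: Ac2O, pyridine, CH2Cl2, 0 °C
Reagents that add atoms: acetic anhydride, CC(=O)OC(C)=O
Why: The primary alcohol is acetylated selectively; the hindered tertiary allylic alcohol does not react under these conditions.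

**Part B – diene 41 from 3-methylfuran-2-carbaldehyde**

Step 18
Reactants: 32 3-methylfuran-2-carbaldehyde; 33 (S)-4-benzyl-3-propanoyl-1,3-oxazolidin-2-one
Product: 35 (S)-4-benzyl-3-[(2S,3S)-3-hydroxy-2-methyl-3-(3-methylfuran-2-yl)propanoyl]-1,3-oxazolidin-2-one, via boron enolate 34 (not isolated)
Conditions: n-Bu2BOTf, i-Pr2NEt, CH2Cl2, –78 → 0 °C; then 32, –78 → 0 °C; then pH 7 buffer, MeOH, 30% H2O2
Reagents that add atoms: none
Why: Evans syn aldol through the (Z)-boron enolate and a chair transition state sets the methyl-bearing carbon (future C10) under auxiliary control; the carbinol centre is erased later.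

Step 19
Reactants: 35 aldol adduct
Product: 36 (1S,2R)-2-methyl-1-(3-methylfuran-2-yl)propane-1,3-diol
Conditions: LiBH4, MeOH (1 equiv), THF, 0 °C
Reagents that add atoms: none
Why: Reductive removal of the auxiliary gives the primary alcohol without touching the C10 stereocentre.

Step 20
Reactants: 36 furyl diol
Product: 37 (4R,5S)-4-hydroxy-5-[(2S)-1-hydroxypropan-2-yl]-2-methylcyclopent-2-en-1-one
Conditions: Dy(OTf)3 (10 mol %), MeCN/H2O, 80 °C
Reagents that add atoms: water, O
Why: Piancatelli rearrangement (furfuryl cation, addition of water at the furan 5-position to supply the ring hydroxyl, ring opening, conrotatory 4π closure) gives the 4,5-trans cyclopentenone; the sense of closure relative to C10 is not expected to be controlled, so the unwanted trans diastereomer (epimeric at both ring centres) would be removed by chromatography, and only the ring carbon bearing the hydroxyl (future C2) matters because the neighbouring ring carbon becomes sp2 in step 24.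

Step 21
Reactants: 37 dihydroxy cyclopentenone
Product: 38 (2S)-2-[(1S,5R)-5-hydroxy-3-methyl-2-oxocyclopent-3-en-1-yl]propanal
Conditions: TEMPO (cat.), PhI(OAc)2, CH2Cl2, 23 °C
Reagents that add atoms: none
Why: Oxoammonium oxidation is selective for the primary over the secondary alcohol.

Step 22
Reactants: 38 hydroxy aldehyde
Product: 39 acetate of 38 (future C2–OAc)
Conditions: Ac2O, pyridine, CH2Cl2, 0 °C
Reagents that add atoms: acetic anhydride, CC(=O)OC(C)=O
Why: Acetylation of the ring hydroxyl installs the C2 acetate of the target with retention.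

Step 23
Reactants: 39 acetoxy aldehyde
Product: 40 allylic alcohol (C9 carbinol with vinyl group; C9 epimers)
Conditions: CrCl2, NiCl2 (cat.), vinyl bromide, DMF, 23 °C
Reagents that add atoms: vinyl bromide, C=CBr
Why: Nozaki–Hiyama–Kishi vinylation adds to the aldehyde only and tolerates the enone and the acetate; the C9 configuration is irrelevant.

Step 24
Reactants: 40 allylic alcohol
Product: 41 5-acetoxy-2-silyloxycyclopentadiene (C1 arm with C9–OTBS, C4 methyl, C5–OTBS, C2–OAc)
Conditions: TBSOTf (2.5 equiv), Et3N, CH2Cl2, –78 → 0 °C; non-aqueous work-up, used at once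
Reagents that add atoms: tert-butyldimethylsilyl triflate, CC(C)(C)[Si](C)(C)OS(=O)(=O)C(F)(F)F
Why: Soft enolisation silylates the carbonyl oxygen and removes the only α'-hydrogen (C1–H), which gives the cross-conjugated silyloxy diene and erases C1; the C9 hydroxyl is silylated in the same operation.

**Part C – union and ring B**

Step 25
Reactants: 41 silyloxy diene; 31 α-methylene lactone
Product: 42 Diels–Alder adduct (norbornene with C5 silyl enol ether, C2–OAc anti to C4=C5, spirolactone at C11')
Conditions: toluene (concentrated), BHT (cat.), 23 → 45 °C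
Reagents that add atoms: none
Why: In this Diels–Alder reaction the 2-silyloxy group makes C1 the nucleophilic terminus, so C1 bonds to the methylene C13' and C3 to C11' (which also avoids two adjacent quaternary centres); the 5-acetoxy group directs the dienophile to its own face, the diene adds to the convex face of the cis-fused lactone (anti to C6'), and the planar lactone carbonyl rather than C7' should sit endo under the C4-methyl-substituted diene, which together set C1, C3 and C11'.

Step 26
Reactants: 42 silyl enol ether adduct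
Product: 44 C5 enol triflate, via cesium enolate 43 (not isolated)
Conditions: CsF, PhNTf2, DME, 23 °C
Reagents that add atoms: N-phenylbis(trifluoromethanesulfonimide), O=S(=O)(N(c1ccccc1)S(=O)(=O)C(F)(F)F)C(F)(F)F
Why: Fluoride cleaves the labile silyl enol ether in preference to the alkyl silyl ether and the regiodefined enolate is trapped on oxygen, with no strong base that would harm the acetates.

Step 27
Reactants: 44 enol triflate
Product: 45 C5 allyl compound
Conditions: allyltributylstannane, Pd(PPh3)4, LiCl, THF, 65 °C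
Reagents that add atoms: allyltributylstannane, C=CC[Sn](CCCC)(CCCC)CCCC
Why: Stille coupling of an alkenyl triflate under neutral conditions installs C6–C7 and keeps the C4=C5 alkene in place.

Step 28
Reactants: 45 C9 silyl ether
Product: 46 C9 allylic alcohol
Conditions: HF·pyridine, pyridine, THF, 0 → 23 °C
Reagents that add atoms: none
Why: The single silyl ether is cleaved without affecting acetates or lactone, and the free allylic hydroxyl assists the metathesis.

Step 29
Reactants: 46 diene
Product: 47 cycloheptenol (ring B closed, C7=C8, C9–OH)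
Conditions: second-generation Grubbs catalyst, CH2Cl2, 40 °C
Reagents that add atoms: none
Why: Ring-closing metathesis joins the two monosubstituted alkenes into the seven-membered ring; the tetrasubstituted C4=C5 and trisubstituted C5'=C6' alkenes are inert.

Step 30
Reactants: 47 cycloheptenol
Product: 48 ring B cycloheptenone (C9 ketone, C7=C8)
Conditions: Dess–Martin periodinane, NaHCO3, CH2Cl2, 23 °C
Reagents that add atoms: none
Why: Buffered oxidation of the allylic alcohol gives the enone without epimerising C10; the tertiary alcohol is inert.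

Step 31
Reactants: 49 2-bromoprop-2-en-1-ol
Product: 50 2-bromo-3-(tert-butyldimethylsilyloxy)propene
Conditions: TBSCl, imidazole, CH2Cl2, 23 °C
Reagents that add atoms: tert-butyldimethylsilyl chloride, CC(C)(C)[Si](C)(C)Cl
Why: Standard silylation of the primary allylic alcohol.

Step 32
Reactants: 48 ring B cycloheptenone; 50 2-bromo-3-(tert-butyldimethylsilyloxy)propene; 51 dioxygen
Product: 54 8-hydroxy-9-oxo compound with the C7 3-(tert-butyldimethylsilyloxy)prop-1-en-2-yl group, via lithium enolate 52 (not isolated), via hydroperoxide 53 (not isolated)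
Conditions: 50 (5 equiv), t-BuLi (10 equiv), Et2O, –78 °C; CuI (2.5 equiv), Me2S, –78 → –50 °C; then 48, THF, –78 °C; then P(OEt)3, O2 (bubbled), –78 °C; aq NH4Cl
Reagents that add atoms: none
Why: The lithium dialkenylcuprate forms a π-complex with the enone, adds oxidatively at C7 and eliminates reductively to form C7–C11 and the regiodefined lithium C8=C9 enolate, which takes up dioxygen at C8 to give a hydroperoxide that the phosphite reduces at once to the alcohol. The closest known reaction type is the vicinal difunctionalisation of cycloalkenones by alkenylcuprate conjugate addition followed by α-hydroxylation of the enolate with O2 and a phosphite. No ring is closed; two bonds (C7–C11, C8–O) and two stereocentres are formed. C7 is set by attack on the exo face of ring B, the side of the C2 bridge whose syn position carries only hydrogen, while the other face is shielded by C13'H2 and the spirolactone. C8 is set by oxygenation anti to the new C7 substituent, which gives the trans pattern of the lactone. The step needs 1,4-addition in the presence of two acetates, two lactones and a free tertiary alcohol, which the soft cuprate at –78 °C (used in excess to allow for the alcohol) should secure, and it needs the hydroperoxide to be reduced before it fragments, which the phosphite present during oxygenation is meant to ensure.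

**Part D – endgame**

Step 33
Reactants: 54 hydroxy ketone
Product: 55 bis(triethylsilyl) ether (C8–OTES, C10'–OTES)
Conditions: TESOTf (3 equiv), 2,6-lutidine, CH2Cl2, –78 → 0 °C
Reagents that add atoms: triethylsilyl triflate, CC[Si](CC)(CC)OS(=O)(=O)C(F)(F)F
Why: Silyl triflate protects the secondary C8 and the tertiary C10' hydroxyls so that only the C9 oxygen is functionalised in the deoxygenation.

Step 34
Reactants: 55 silyloxy ketone
Product: 56 C9 alcohol (epimers)
Conditions: NaBH4, MeOH/THF, –40 → 0 °C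
Reagents that add atoms: none
Why: Borohydride reduces the ketone at low temperature faster than it attacks acetates or lactones; the C9 configuration is irrelevant.

Step 35
Reactants: 56 C9 alcohol
Product: 57 C9 O-phenyl thionocarbonate
Conditions: PhOC(S)Cl, DMAP, pyridine, CH2Cl2, 23 °C
Reagents that add atoms: O-phenyl chlorothionoformate, S=C(Cl)Oc1ccccc1
Why: Acylation under non-basic conditions gives the radical precursor of the Barton–McCombie deoxygenation.

Step 36
Reactants: 57 thionocarbonate
Product: 58 9-deoxy compound (C9 methylene)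
Conditions: n-Bu3SnH, AIBN, toluene, 90 °C
Reagents that add atoms: none
Why: Barton–McCombie deoxygenation gives a secondary C9 radical that is reduced by the stannane; cyclisation onto the C11 alkene would be 4-exo or 5-endo and is not expected, and no stereocentre is affected.

Step 37
Reactants: 58 tris-silyl ether
Product: 59 triol (C8–OH, C12–OH, C10'–OH)
Conditions: HF·pyridine, pyridine, THF, 0 → 23 °C
Reagents that add atoms: none
Why: Buffered HF cleaves the three silyl ethers and leaves both acetates and the spirolactone intact.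

Step 38
Reactants: 59 triol
Product: 60 target CNP0257312.1
Conditions: MnO2 (activated, excess), CH2Cl2, 23 °C
Reagents that add atoms: none
Why: MnO2 oxidises only the allylic primary C12 alcohol to the enal, the C8 hydroxyl closes the lactol, and further oxidation gives the trans-fused α-methylene-γ-butyrolactone (oxidative lactonisation); the tertiary alcohol cannot be oxidised.

**Compound list**

1 | (S)-(+)-carvone | CC1=CC[C@@H](CC1=O)C(C)=C | starting material
2 | (5S)-5-(3-chloroprop-1-en-2-yl)-2-methylcyclohex-2-en-1-one | O=C1C[C@@H](C(=C)CCl)CC=C1C | intermediate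
3 | allylic acetate of 4 | O=C1C[C@@H](C(=C)COC(C)=O)CC=C1C | intermediate
4 | (5S)-5-(3-hydroxyprop-1-en-2-yl)-2-methylcyclohex-2-en-1-one | O=C1C[C@@H](C(=C)CO)CC=C1C | intermediate
5 | (5S)-5-[3-(tert-butyldimethylsilyloxy)prop-1-en-2-yl]-2-methylcyclohex-2-en-1-one | O=C1C[C@@H](C(=C)CO[Si](C)(C)C(C)(C)C)CC=C1C | intermediate
6 | (1S,5S)-5-[3-(tert-butyldimethylsilyloxy)prop-1-en-2-yl]-2-methylcyclohex-2-en-1-ol | O[C@H]1C[C@@H](C(=C)CO[Si](C)(C)C(C)(C)C)CC=C1C | intermediate
7 | all-cis epoxy alcohol | O[C@H]1C[C@@H](C(=C)CO[Si](C)(C)C(C)(C)C)C[C@H]2O[C@@]12C | intermediate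
8 | hydroxy selenide | O[C@H]1C[C@@H](C(=C)CO[Si](C)(C)C(C)(C)C)C[C@H]([Se]c2ccccc2)[C@@]1(C)O | intermediate
9 | selenoxide | O[C@H]1C[C@@H](C(=C)CO[Si](C)(C)C(C)(C)C)C[C@H]([Se](=O)c2ccccc2)[C@@]1(C)O | intermediate
10 | 5-[3-(tert-butyldimethylsilyloxy)prop-1-en-2-yl]-2-methylcyclohex-3-ene-1,2-diol | O[C@H]1C[C@@H](C(=C)CO[Si](C)(C)C(C)(C)C)C=C[C@@]1(C)O | intermediate
11 | 5-(3-hydroxyprop-1-en-2-yl)-2-methylcyclohex-3-ene-1,2-diol | O[C@H]1C[C@@H](C(=C)CO)C=C[C@@]1(C)O | intermediate
12 | organomercurial | O[C@H]1C[C@H]2C(=C)CO[C@H]2[C@H]([Hg]OC(=O)C(F)(F)F)[C@@]1(C)O | intermediate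
13 | cis-fused 6-methyl-3-methylideneoctahydro-1-benzofuran-5,6-diol | O[C@H]1C[C@H]2C(=C)CO[C@H]2C[C@@]1(C)O | intermediate
14 | 6-hydroxy-6-methyl-3-methylidenehexahydro-1-benzofuran-5(4H)-one | O=C1C[C@H]2C(=C)CO[C@H]2C[C@@]1(C)O | intermediate
15 | tert-butyldimethylsilyl ether of 14 | O=C1C[C@H]2C(=C)CO[C@H]2C[C@@]1(C)O[Si](C)(C)C(C)(C)C | intermediate
16 | 2,4,6-triisopropylbenzenesulfonylhydrazone of 15 | CC(C)c1cc(C(C)C)c(S(=O)(=O)NN=C2C[C@H]3C(=C)CO[C@H]3C[C@@]2(C)O[Si](C)(C)C(C)(C)C)c(C(C)C)c1 | intermediate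
17 | allyloxy(tert-butyl)dimethylsilane | C=CCO[Si](C)(C)C(C)(C)C | starting material
18 | pinacolborane | CC1(C)OBOC1(C)C | starting material
19 | tert-butyldimethyl[3-(4,4,5,5-tetramethyl-1,3,2-dioxaborolan-2-yl)propoxy]silane | CC(C)(C)[Si](C)(C)OCCCB1OC(C)(C)C(C)(C)O1 | intermediate
20 | ethyl 2,4,6-triisopropylbenzoate | CCOC(=O)c1c(C(C)C)cc(C(C)C)cc1C(C)C | starting material
21 | (S)-1-lithioethyl 2,4,6-triisopropylbenzoate | C[C@H]([Li])OC(=O)c1c(C(C)C)cc(C(C)C)cc1C(C)C | intermediate
22 | boronate complex of 21 and 19 | C[C@H]([B-]1(CCCO[Si](C)(C)C(C)(C)C)OC(C)(C)C(C)(C)O1)OC(=O)c1c(C(C)C)cc(C(C)C)cc1C(C)C.[Li+] | intermediate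
23 | (R)-tert-butyldimethyl{[4-(4,4,5,5-tetramethyl-1,3,2-dioxaborolan-2-yl)pentyl]oxy}silane | C[C@H](CCCO[Si](C)(C)C(C)(C)C)B1OC(C)(C)C(C)(C)O1 | intermediate
24 | C5' alkenyllithium | [Li]C1=C[C@H]2C(=C)CO[C@H]2C[C@@]1(C)O[Si](C)(C)C(C)(C)C | intermediate
25 | alkenyl boronate complex | C[C@H](CCCO[Si](C)(C)C(C)(C)C)[B-]3(OC(C)(C)C(C)(C)O3)C1=C[C@H]2C(=C)CO[C@H]2C[C@@]1(C)O[Si](C)(C)C(C)(C)C.[Li+] | intermediate
26 | β-phenylselanyl boronic ester (boron and selenium cis) | C[C@H](CCCO[Si](C)(C)C(C)(C)C)C1(B3OC(C)(C)C(C)(C)O3)C([Se]c4ccccc4)[C@H]2C(=C)CO[C@H]2C[C@@]1(C)O[Si](C)(C)C(C)(C)C | intermediate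
27 | selenoxide of 26 | C[C@H](CCCO[Si](C)(C)C(C)(C)C)C1(B3OC(C)(C)C(C)(C)O3)C([Se](=O)c4ccccc4)[C@H]2C(=C)CO[C@H]2C[C@@]1(C)O[Si](C)(C)C(C)(C)C | intermediate
28 | coupled cyclic ether (C5' side chain, C5'=C6') | C[C@H](CCCO[Si](C)(C)C(C)(C)C)C1=C[C@H]2C(=C)CO[C@H]2C[C@@]1(C)O[Si](C)(C)C(C)(C)C | intermediate
29 | bis-silylated α-methylene lactone | C=C1C(=O)O[C@H]2C[C@@](C)(O[Si](C)(C)C(C)(C)C)C([C@H](C)CCCO[Si](C)(C)C(C)(C)C)=C[C@@H]12 | intermediate
30 | dihydroxy lactone | C=C1C(=O)O[C@H]2C[C@@](C)(O)C([C@H](C)CCCO)=C[C@@H]12 | intermediate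
31 | (4R)-4-[(3aS,6R,7aS)-6-hydroxy-6-methyl-3-methylidene-2-oxo-2,3,3a,6,7,7a-hexahydro-1-benzofuran-5-yl]pentyl acetate | C=C1C(=O)O[C@H]2C[C@@](C)(O)C([C@H](C)CCCOC(C)=O)=C[C@@H]12 | intermediate
32 | 3-methylfuran-2-carbaldehyde | Cc1ccoc1C=O | starting material
33 | (S)-4-benzyl-3-propanoyl-1,3-oxazolidin-2-one | CCC(=O)N1[C@@H](Cc2ccccc2)COC1=O | starting material
34 | (Z)-dibutylboron enolate of 33 | CCCCB(CCCC)O/C(=C\C)N1[C@@H](Cc2ccccc2)COC1=O | intermediate
35 | (S)-4-benzyl-3-[(2S,3S)-3-hydroxy-2-methyl-3-(3-methylfuran-2-yl)propanoyl]-1,3-oxazolidin-2-one | O=C1OC[C@H](Cc2ccccc2)N1C(=O)[C@@H](C)[C@H](O)c1occc1C | intermediate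
36 | (1S,2R)-2-methyl-1-(3-methylfuran-2-yl)propane-1,3-diol | OC[C@@H](C)[C@H](O)c1occc1C | intermediate
37 | (4R,5S)-4-hydroxy-5-[(2S)-1-hydroxypropan-2-yl]-2-methylcyclopent-2-en-1-one | O=C1C(C)=C[C@@H](O)[C@@H]1[C@H](C)CO | intermediate
38 | (2S)-2-[(1S,5R)-5-hydroxy-3-methyl-2-oxocyclopent-3-en-1-yl]propanal | O=C1C(C)=C[C@@H](O)[C@@H]1[C@H](C)C=O | intermediate
39 | acetate of 38 | O=C1C(C)=C[C@@H](OC(C)=O)[C@@H]1[C@H](C)C=O | intermediate
40 | C9 allylic alcohol on the cyclopentenone (epimers) | O=C1C(C)=C[C@@H](OC(C)=O)[C@@H]1[C@H](C)C(O)C=C | intermediate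
41 | 5-acetoxy-2-silyloxycyclopentadiene | CC(=O)O[C@@H]1C=C(C)C(O[Si](C)(C)C(C)(C)C)=C1[C@H](C)C(O[Si](C)(C)C(C)(C)C)C=C | intermediate
42 | Diels–Alder adduct | C=CC(O[Si](C)(C)C(C)(C)C)[C@@H](C)[C@]34C[C@]5(C(=O)O[C@H]6C[C@@](C)(O)C([C@H](C)CCCOC(C)=O)=C[C@H]65)[C@H](C(C)=C3O[Si](C)(C)C(C)(C)C)[C@H]4OC(C)=O | intermediate
43 | cesium enolate | C=CC(O[Si](C)(C)C(C)(C)C)[C@@H](C)[C@]34C[C@]5(C(=O)O[C@H]6C[C@@](C)(O)C([C@H](C)CCCOC(C)=O)=C[C@H]65)[C@H](C(C)=C3[O-])[C@H]4OC(C)=O.[Cs+] | intermediate
44 | C5 enol triflate | C=CC(O[Si](C)(C)C(C)(C)C)[C@@H](C)[C@]34C[C@]5(C(=O)O[C@H]6C[C@@](C)(O)C([C@H](C)CCCOC(C)=O)=C[C@H]65)[C@H](C(C)=C3OS(=O)(=O)C(F)(F)F)[C@H]4OC(C)=O | intermediate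
45 | C5 allyl compound | C=CC(O[Si](C)(C)C(C)(C)C)[C@@H](C)[C@]34C[C@]5(C(=O)O[C@H]6C[C@@](C)(O)C([C@H](C)CCCOC(C)=O)=C[C@H]65)[C@H](C(C)=C3CC=C)[C@H]4OC(C)=O | intermediate
46 | C9 allylic alcohol of the adduct | C=CC(O)[C@@H](C)[C@]34C[C@]5(C(=O)O[C@H]6C[C@@](C)(O)C([C@H](C)CCCOC(C)=O)=C[C@H]65)[C@H](C(C)=C3CC=C)[C@H]4OC(C)=O | intermediate
47 | cycloheptenol | C2=CC(O)[C@@H](C)[C@]34C[C@]5(C(=O)O[C@H]6C[C@@](C)(O)C([C@H](C)CCCOC(C)=O)=C[C@H]65)[C@H](C(C)=C3C2)[C@H]4OC(C)=O | intermediate
48 | ring B cycloheptenone | C2=CC(=O)[C@@H](C)[C@]34C[C@]5(C(=O)O[C@H]6C[C@@](C)(O)C([C@H](C)CCCOC(C)=O)=C[C@H]65)[C@H](C(C)=C3C2)[C@H]4OC(C)=O | intermediate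
49 | 2-bromoprop-2-en-1-ol | C=C(Br)CO | starting material
50 | 2-bromo-3-(tert-butyldimethylsilyloxy)propene | C=C(Br)CO[Si](C)(C)C(C)(C)C | intermediate
51 | dioxygen | O=O | starting material
52 | lithium C8 enolate | C2=C(O[Li])[C@@H](C)[C@]34C[C@]5(C(=O)O[C@H]6C[C@@](C)(O)C([C@H](C)CCCOC(C)=O)=C[C@H]65)[C@H](C(C)=C3C[C@H]2C(=C)CO[Si](C)(C)C(C)(C)C)[C@H]4OC(C)=O | intermediate
53 | C8 hydroperoxide | OO[C@@H]2C(=O)[C@@H](C)[C@]34C[C@]5(C(=O)O[C@H]6C[C@@](C)(O)C([C@H](C)CCCOC(C)=O)=C[C@H]65)[C@H](C(C)=C3C[C@H]2C(=C)CO[Si](C)(C)C(C)(C)C)[C@H]4OC(C)=O | intermediate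
54 | 8-hydroxy-9-oxo C7 allyl silyl ether | O[C@@H]2C(=O)[C@@H](C)[C@]34C[C@]5(C(=O)O[C@H]6C[C@@](C)(O)C([C@H](C)CCCOC(C)=O)=C[C@H]65)[C@H](C(C)=C3C[C@H]2C(=C)CO[Si](C)(C)C(C)(C)C)[C@H]4OC(C)=O | intermediate
55 | bis(triethylsilyl) ether | CC[Si](CC)(CC)O[C@@H]2C(=O)[C@@H](C)[C@]34C[C@]5(C(=O)O[C@H]6C[C@@](C)(O[Si](CC)(CC)CC)C([C@H](C)CCCOC(C)=O)=C[C@H]65)[C@H](C(C)=C3C[C@H]2C(=C)CO[Si](C)(C)C(C)(C)C)[C@H]4OC(C)=O | intermediate
56 | C9 alcohol (epimers) | CC[Si](CC)(CC)O[C@@H]2C(O)[C@@H](C)[C@]34C[C@]5(C(=O)O[C@H]6C[C@@](C)(O[Si](CC)(CC)CC)C([C@H](C)CCCOC(C)=O)=C[C@H]65)[C@H](C(C)=C3C[C@H]2C(=C)CO[Si](C)(C)C(C)(C)C)[C@H]4OC(C)=O | intermediate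
57 | C9 O-phenyl thionocarbonate | CC[Si](CC)(CC)O[C@@H]2C(OC(=S)Oc7ccccc7)[C@@H](C)[C@]34C[C@]5(C(=O)O[C@H]6C[C@@](C)(O[Si](CC)(CC)CC)C([C@H](C)CCCOC(C)=O)=C[C@H]65)[C@H](C(C)=C3C[C@H]2C(=C)CO[Si](C)(C)C(C)(C)C)[C@H]4OC(C)=O | intermediate
58 | 9-deoxy compound | CC[Si](CC)(CC)O[C@@H]2C[C@@H](C)[C@]34C[C@]5(C(=O)O[C@H]6C[C@@](C)(O[Si](CC)(CC)CC)C([C@H](C)CCCOC(C)=O)=C[C@H]65)[C@H](C(C)=C3C[C@H]2C(=C)CO[Si](C)(C)C(C)(C)C)[C@H]4OC(C)=O | intermediate
59 | triol | O[C@@H]2C[C@@H](C)[C@]34C[C@]5(C(=O)O[C@H]6C[C@@](C)(O)C([C@H](C)CCCOC(C)=O)=C[C@H]65)[C@H](C(C)=C3C[C@H]2C(=C)CO)[C@H]4OC(C)=O | intermediate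
60 | CNP0257312.1 | C=C1C(=O)O[C@@H]2C[C@@H](C)[C@]34C[C@]5(C(=O)O[C@H]6C[C@@](C)(O)C([C@H](C)CCCOC(C)=O)=C[C@H]65)[C@H](C(C)=C3C[C@@H]12)[C@H]4OC(C)=O | target

**Step count**

Total: 38 steps. Longest linear sequence: 28 steps from (S)-carvone (steps 1–11, 14–17, 25–30, 32–38).

**Steps most likely to fail**

1. Step 25 (Diels–Alder). The silyloxy diene may isomerise by 1,5-hydrogen shift before it is trapped, or it may react through a stepwise polar path that erodes the syn-to-acetoxy and endo selectivity. Fallback: setting out from 41, the silyl enol ether is converted with CsF and PhNTf2 into the dienyl triflate F1, and Stille coupling with allyltributylstannane (Pd(PPh3)4, LiCl, THF, 23 °C) gives the 5-acetoxy-1,2,3-trialkylcyclopentadiene F2. This non-polarised diene would be combined with 31 in a concerted cycloaddition under high pressure (about 10 kbar, CH2Cl2, 23 °C), where only the 5-acetoxy group and sterics steer the approach. The product is the C5 allyl adduct, so the route is rejoined at 45 and steps 26 and 27 fall away.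

2. Step 32 (key step). The secondary α-hydroperoxide may be over-oxidised or cleaved, copper species may be oxidised competitively by dioxygen, or the anti selectivity at C8 may be low. Fallback: setting out from 48 and the same cuprate from 50, the enolate is quenched with Me3SiCl and Et3N at –78 °C to give the isolable silyl enol ether F3 (the tertiary alcohol is silylated as well). Rubottom oxidation with dimethyldioxirane (1 equiv, acetone/CH2Cl2, –78 °C) on the face anti to the C7 substituent gives the 8-trimethylsilyloxy ketone F4, and citric acid in methanol removes both trimethylsilyl groups. The route is rejoined at 54.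

3. Step 14 (Shapiro–boronate coupling). Fragmentation of the hindered hydrazone may be incomplete and the alkenyllithium may be quenched before it meets the boronic ester, so that the boronate complex does not form cleanly. Fallback: setting out from 15, condensation with hydrazine hydrate (Et3N, EtOH, 78 °C) gives the hydrazone F5, and iodine with 1,1,3,3-tetramethylguanidine in THF gives the alkenyl iodide F6. Iodine–lithium exchange with t-BuLi (2 equiv, THF, –78 °C) then delivers the alkenyllithium cleanly at low temperature. The route is rejoined at 24, which is carried on to 28 with 23, PhSeCl and m-CPBA as in step 14.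

**Further compounds**

F1 | step 25 | dienyl triflate | CC(=O)O[C@@H]1C=C(C)C(OS(=O)(=O)C(F)(F)F)=C1[C@H](C)C(O[Si](C)(C)C(C)(C)C)C=C
F2 | step 25 | 5-acetoxy-2-allylcyclopentadiene | CC(=O)O[C@@H]1C=C(C)C(CC=C)=C1[C@H](C)C(O[Si](C)(C)C(C)(C)C)C=C
F3 | step 32 | C8=C9 trimethylsilyl enol ether (C10' trimethylsilyl ether) | C2=C(O[Si](C)(C)C)[C@@H](C)[C@]34C[C@]5(C(=O)O[C@H]6C[C@@](C)(O[Si](C)(C)C)C([C@H](C)CCCOC(C)=O)=C[C@H]65)[C@H](C(C)=C3C[C@H]2C(=C)CO[Si](C)(C)C(C)(C)C)[C@H]4OC(C)=O
F4 | step 32 | 8-trimethylsilyloxy ketone | C[Si](C)(C)O[C@@H]2C(=O)[C@@H](C)[C@]34C[C@]5(C(=O)O[C@H]6C[C@@](C)(O[Si](C)(C)C)C([C@H](C)CCCOC(C)=O)=C[C@H]65)[C@H](C(C)=C3C[C@H]2C(=C)CO[Si](C)(C)C(C)(C)C)[C@H]4OC(C)=O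
F5 | step 14 | hydrazone of 15 | NN=C2C[C@H]3C(=C)CO[C@H]3C[C@@]2(C)O[Si](C)(C)C(C)(C)C
F6 | step 14 | C5' alkenyl iodide | IC1=C[C@H]2C(=C)CO[C@H]2C[C@@]1(C)O[Si](C)(C)C(C)(C)C
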